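The route rests on opening the pyran ring of the 2H-chromene at O1–C2 and at C3=C4. C2, the sole stereocentre, is quaternary: it holds O1, a methyl group, the CH2O arm and the C3=C4 double bond. That pattern arises when a phenol oxygen attacks the tertiary terminus of the allyl unit generated from isoprene monoepoxide. A palladium-catalysed dynamic kinetic asymmetric etherification therefore joins the 4-OH of 5-vinyl-2,4-dihydroxyacetophenone to the racemic epoxide in one operation and fixes C2 as (R) from both epoxide enantiomers. The product is a diene that ring-closing metathesis converts into the chromene. The feruloyl ester is attached at the end.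

Key step: step 3

Remark: the (S,S) antipode of the DACH-phenyl Trost ligand, N,N'-[(1S,2S)-cyclohexane-1,2-diyl]bis[2-(diphenylphosphanyl)benzamide], is assumed, not confirmed, to give the (R) ether; the sense would be checked on the first run and the (R,R) ligand used in the same way if the (S) ether formed.

Step 1
Reactants: 1 2,4-dihydroxyacetophenone
Product: 2 5-bromo-2,4-dihydroxyacetophenone
Conditions: NBS (1.0 equiv), MeCN, 0 °C to rt
Reagents that add atoms: N-bromosuccinimide, O=C1CCC(=O)N1Br
Why: Electrophilic aromatic bromination of the doubly activated ring should go to C5, which is para to the 2-OH, ortho to the 4-OH and less crowded than C3 between the two hydroxyls, while one equivalent of reagent at low temperature limits dibromination.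

Step 2
Reactants: 2 5-bromo-2,4-dihydroxyacetophenone; 3 potassium vinyltrifluoroborate
Product: 4 5-vinyl-2,4-dihydroxyacetophenone
Conditions: PdCl2(dppf)·CH2Cl2 (3 mol%), K2CO3 (3 equiv), 1,4-dioxane/H2O 4:1, 85 °C, BHT (trace)
Reagents that add atoms: none
Why: Suzuki–Miyaura coupling of an aryl bromide with a vinyltrifluoroborate tolerates free phenols under aqueous carbonate and installs the carbon that becomes C4 of the chromene, with the radical inhibitor and prompt use protecting the hydroxystyrene from polymerisation.

Step 3
Reactants: 4 5-vinyl-2,4-dihydroxyacetophenone; 5 racemic 2-methyl-2-vinyloxirane (isoprene monoepoxide, 1.2 equiv)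
Product: 6 (R)-1-[5-ethenyl-2-hydroxy-4-[(1-hydroxy-2-methylbut-3-en-2-yl)oxy]phenyl]ethanone
Conditions: Pd2(dba)3·CHCl3 (1 mol%), (S,S)-DACH-phenyl Trost ligand (3 mol%), degassed CH2Cl2 (dilute), 0 °C to rt, stopped at full conversion
Reagents that add atoms: none
Why: Zerovalent palladium opens the vinyl epoxide with inversion to a zwitterionic pi-allyl alkoxide, and the two diastereomeric complexes formed from the two enantiomers of 5 interconvert through an eta-1 allyl bound at the unsubstituted CH2 terminus faster than either is trapped. The alkoxide deprotonates the more acidic 4-OH of 4 and holds the phenoxide by hydrogen bonding and ion pairing beside the tertiary terminus, where it attacks anti to palladium and forms the O1–C2 aryl ether bond of the branched product. The closest known reaction type is the Trost palladium-catalysed dynamic kinetic asymmetric allylic alkylation of isoprene monoepoxide with oxygen pronucleophiles. No ring is closed here, and the new stereocentre C2 is set as (R) by the chiral pocket of the diphosphine ligand, which lets one of the equilibrating complexes react much faster than the other. Three selectivities are needed: enantioselection, secured by the ligand together with the fast pi-sigma-pi equilibration; branched over linear attack, secured by the alkoxide-directed delivery; and 4-OH over 2-OH, secured by the hydrogen bond of the 2-OH to the acetyl group, which lowers its acidity and nucleophilicity. Because the electron-poor aryloxide is a fair leaving group, the reaction is kept at or below room temperature and worked up at full conversion so that the tertiary ether does not re-ionise to the linear isomer.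

Step 4
Reactants: 6 (R)-1-[5-ethenyl-2-hydroxy-4-[(1-hydroxy-2-methylbut-3-en-2-yl)oxy]phenyl]ethanone
Product: 7 (R)-1-[7-hydroxy-2-(hydroxymethyl)-2-methyl-2H-chromen-6-yl]ethanone
Conditions: second-generation Grubbs catalyst RuCl2(=CHPh)(PCy3)(H2IMes) (3 mol%), CH2Cl2 (0.01 M), 40 °C
Reagents that add atoms: none
Why: Ring-closing metathesis between the styrene and the vinyl group on C2 closes the six-membered pyran ring as the C3=C4 alkene with loss of ethylene, a known entry to 2H-chromenes that tolerates free hydroxyl groups and leaves C2 untouched.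

Step 5
Reactants: 8 trans-ferulic acid
Product: 10 4-O-TBS-ferulic acid, via bis-TBS ferulate 9 (not isolated)
Conditions: TBSCl (2.4 equiv), imidazole (5 equiv), DMF, rt; then AcOH/THF/H2O 3:1:1, rt
Reagents that add atoms: tert-butyldimethylsilyl chloride, CC(C)(C)[Si](C)(C)Cl
Why: Silylation of both acidic hydroxyls followed by mild aqueous acid, which hydrolyses the labile silyl ester but not the aryl silyl ether, is the standard protection of a hydroxycinnamic acid and leaves the E alkene unchanged.

Step 6
Reactants: 7 (R)-1-[7-hydroxy-2-(hydroxymethyl)-2-methyl-2H-chromen-6-yl]ethanone; 10 4-O-TBS-ferulic acid (1.05 equiv)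
Product: 11 [(2R)-6-acetyl-7-hydroxy-2-methyl-2H-chromen-2-yl]methyl (E)-3-[4-(tert-butyldimethylsilyloxy)-3-methoxyphenyl]prop-2-enoate
Conditions: DCC (1.2 equiv), DMAP (0.1 equiv), CH2Cl2, 0 °C to rt
Reagents that add atoms: none
Why: Steglich esterification should acylate the primary alcohol only, because the 7-OH is tied up in a hydrogen bond to the 6-acetyl group and is a poor nucleophile, and acyl transfer is not hampered by the neighbouring quaternary carbon in the way an SN2 reaction would be.

Step 7
Reactants: 11 [(2R)-6-acetyl-7-hydroxy-2-methyl-2H-chromen-2-yl]methyl (E)-3-[4-(tert-butyldimethylsilyloxy)-3-methoxyphenyl]prop-2-enoate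
Product: 12 [(2R)-6-acetyl-7-hydroxy-2-methyl-2H-chromen-2-yl]methyl (E)-3-(4-hydroxy-3-methoxyphenyl)prop-2-enoate (CNP0375196.1)
Conditions: Bu4NF (1.1 equiv), AcOH (1.2 equiv), THF, 0 °C
Reagents that add atoms: none
Why: Fluoride-mediated desilylation cleaves the aryl silyl ether rapidly, and the acetic acid buffer keeps the medium non-basic so that the cinnamate ester and the chromene survive.

Compound list
1 | 2,4-dihydroxyacetophenone | CC(=O)c1ccc(O)cc1O | starting material
2 | 5-bromo-2,4-dihydroxyacetophenone | CC(=O)c1cc(Br)c(O)cc1O | intermediate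
3 | potassium vinyltrifluoroborate | C=C[B-](F)(F)F.[K+] | starting material
4 | 5-vinyl-2,4-dihydroxyacetophenone | CC(=O)c1cc(C=C)c(O)cc1O | intermediate
5 | racemic 2-methyl-2-vinyloxirane (isoprene monoepoxide) | CC1(C=C)CO1 | starting material
6 | (R)-1-[5-ethenyl-2-hydroxy-4-[(1-hydroxy-2-methylbut-3-en-2-yl)oxy]phenyl]ethanone | OC[C@@](C)(C=C)Oc1cc(O)c(C(C)=O)cc1C=C | intermediate
7 | (R)-1-[7-hydroxy-2-(hydroxymethyl)-2-methyl-2H-chromen-6-yl]ethanone | OC[C@@]1(C)C=Cc2cc(C(C)=O)c(O)cc2O1 | intermediate
8 | trans-ferulic acid | COc1cc(/C=C/C(=O)O)ccc1O | starting material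
9 | tert-butyldimethylsilyl (E)-3-[4-(tert-butyldimethylsilyloxy)-3-methoxyphenyl]prop-2-enoate (bis-TBS ferulate) | COc1cc(/C=C/C(=O)O[Si](C)(C)C(C)(C)C)ccc1O[Si](C)(C)C(C)(C)C | intermediate
10 | (E)-3-[4-(tert-butyldimethylsilyloxy)-3-methoxyphenyl]prop-2-enoic acid (4-O-TBS-ferulic acid) | COc1cc(/C=C/C(=O)O)ccc1O[Si](C)(C)C(C)(C)C | intermediate
11 | [(2R)-6-acetyl-7-hydroxy-2-methyl-2H-chromen-2-yl]methyl (E)-3-[4-(tert-butyldimethylsilyloxy)-3-methoxyphenyl]prop-2-enoate | COc1cc(/C=C/C(=O)OC[C@@]2(C)C=Cc3cc(C(C)=O)c(O)cc3O2)ccc1O[Si](C)(C)C(C)(C)C | intermediate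
12 | [(2R)-6-acetyl-7-hydroxy-2-methyl-2H-chromen-2-yl]methyl (E)-3-(4-hydroxy-3-methoxyphenyl)prop-2-enoate | COc1cc(/C=C/C(=O)OC[C@@]2(C)C=Cc3cc(C(C)=O)c(O)cc3O2)ccc1O | target

Total step count: 7 steps, with the two-stage protection of ferulic acid counted as one operation.
Longest linear sequence: 6 steps (1 to 2 to 4 to 6 to 7 to 11 to 12).

Steps most likely to fail

Step 3. Capture of the pi-allyl by the acidic, ortho-substituted phenoxide may outrun the equilibration of the diastereomeric complexes and erode the enantiomeric purity. Re-ionisation of the electron-poor tertiary aryl ether may also leak material to the linear ether. The fallback sets out from 4 and returns at 6. It replaces the epoxide by a geometrically defined, O-protected linear allyl carbonate, so that no free alkoxide is present and the selection is made on a neutral pi-allyl. Horner–Wadsworth–Emmons olefination of commercial 1-(tert-butyldimethylsilyloxy)propan-2-one with triethyl phosphonoacetate (NaH, THF) should give ethyl (E)-4-(tert-butyldimethylsilyloxy)-3-methylbut-2-enoate F1. Reduction with i-Bu2AlH (CH2Cl2, −78 °C) should give (E)-4-(tert-butyldimethylsilyloxy)-3-methylbut-2-en-1-ol F2. Methyl chloroformate and pyridine should then give (E)-4-(tert-butyldimethylsilyloxy)-3-methylbut-2-en-1-yl methyl carbonate F3. Asymmetric allylic etherification of 4 with this carbonate (Pd2(dba)3·CHCl3, DACH-phenyl Trost ligand, CH2Cl2, rt) is a known way to tertiary aryl ethers from phenols and E-trisubstituted allyl carbonates. It should give (R)-1-[4-({1-[(tert-butyldimethylsilyl)oxy]-2-methylbut-3-en-2-yl}oxy)-5-ethenyl-2-hydroxyphenyl]ethanone F4, with the ligand antipode chosen by the same check as in the main route. Bu4NF buffered with AcOH (THF, rt) then frees the primary alcohol and gives 6.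

Step 2. Oxidative addition into the doubly deprotonated bromoresorcinol may be slow and give way to protodebromination, and the free hydroxystyrene may oligomerise under hot basic conditions. The fallback sets out from 2 and returns at 6, reversing the order of the two bond formations so that no free ortho-hydroxystyrene is handled. Bromophenol 2 is first etherified with 5 under the conditions of step 3 to give (R)-1-[5-bromo-2-hydroxy-4-[(1-hydroxy-2-methylbut-3-en-2-yl)oxy]phenyl]ethanone F5. This bromide is then vinylated with 3 under a Suzuki–Miyaura protocol that inserts into the C–Br bond at low temperature (Pd(OAc)2, SPhos, K3PO4, THF/H2O, 40 °C). The mild temperature keeps ionisation of the tertiary allyl aryl ether by zerovalent palladium to a minimum. The product is 6.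

Step 6. Acylation of the primary alcohol next to the quaternary carbon may be slow enough for rearrangement of the activated acid to an N-acylurea and for DMAP-promoted acylation of the 7-OH to compete. The fallback sets out from 7 and returns at 11. It makes the ester bond with a small, highly reactive acid and builds the cinnamate alkene afterwards. Coupling of 7 with diethylphosphonoacetic acid (DCC, CH2Cl2, no DMAP) should give [(2R)-6-acetyl-7-hydroxy-2-methyl-2H-chromen-2-yl]methyl 2-(diethoxyphosphoryl)acetate F6. Vanillin is silylated (TBSCl, imidazole, DMF) to 4-(tert-butyldimethylsilyloxy)-3-methoxybenzaldehyde F7. A Masamune–Roush Horner–Wadsworth–Emmons reaction of the two (LiCl, i-Pr2NEt, MeCN, rt) should form the E alkene and give 11, which goes on to step 7.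

Further compounds
F1 | step 3 | ethyl (E)-4-(tert-butyldimethylsilyloxy)-3-methylbut-2-enoate | CCOC(=O)/C=C(\C)CO[Si](C)(C)C(C)(C)C
F2 | step 3 | (E)-4-(tert-butyldimethylsilyloxy)-3-methylbut-2-en-1-ol | OC/C=C(\C)CO[Si](C)(C)C(C)(C)C
F3 | step 3 | (E)-4-(tert-butyldimethylsilyloxy)-3-methylbut-2-en-1-yl methyl carbonate | COC(=O)OC/C=C(\C)CO[Si](C)(C)C(C)(C)C
F4 | step 3 | (R)-1-[4-({1-[(tert-butyldimethylsilyl)oxy]-2-methylbut-3-en-2-yl}oxy)-5-ethenyl-2-hydroxyphenyl]ethanone | CC(C)(C)[Si](C)(C)OC[C@@](C)(C=C)Oc1cc(O)c(C(C)=O)cc1C=C
F5 | step 2 | (R)-1-[5-bromo-2-hydroxy-4-[(1-hydroxy-2-methylbut-3-en-2-yl)oxy]phenyl]ethanone | OC[C@@](C)(C=C)Oc1cc(O)c(C(C)=O)cc1Br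
F6 | step 6 | [(2R)-6-acetyl-7-hydroxy-2-methyl-2H-chromen-2-yl]methyl 2-(diethoxyphosphoryl)acetate | CCOP(=O)(OCC)CC(=O)OC[C@@]1(C)C=Cc2cc(C(C)=O)c(O)cc2O1
F7 | step 6 | 4-(tert-butyldimethylsilyloxy)-3-methoxybenzaldehyde | COc1cc(C=O)ccc1O[Si](C)(C)C(C)(C)C
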